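If the dusk curve stops at 30% of its 10 mM of starting material, then something stopped it, and I want to know what before I say anything about three new flasks that vary the reagent and carry less free catalyst than dusk.

the same everywhere: starting material 10 mM; added ligand 12 µM
- dusk: reagent 4 mM; free catalyst 15 µM (in portions, 2); run made earlier; portions every 20 s
- birch: reagent 4.00 mM; free catalyst 10 µM (in portions, 2); the portions of free catalyst follow each other after 20 s, the first at the start; time 3.0 min
- larch: reagent 12.0 mM; free catalyst 10 µM (in portions, 2); the portions of free catalyst follow each other after 20 s, the first at the start; time 3.0 min
- oak: reagent 40.0 mM; free catalyst 10 µM (in portions, 2); the portions of free catalyst follow each other after 20 s, the first at the start; time 3.0 min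

dusk run (percent of the starting material charged)

| time / s | target / % |
|---|---|
| 15.0 | 13 |
| 40.0 | 23 |
| 80.0 | 30 |
| 120 | 30 |

(standard deviation of a reading: 2 percentage points)

- amount of target at the end, in percent of the starting material charged for birch, larch, oak, in this order
- how the row runs (falls, then rises / hardly changes / falls all the way / rises, then falls / rises all the way)

- "hardly changes" means that all values lie within two and a half points (for a concentration: within two and a half percent of the largest)
- no earlier run changes the charge of free catalyst; that part of a forecast is a guess

The dusk readings stand level at 80.0 s and 120 s, and the new flasks run longer than that, so I treat time as sufficient, although that is a guess with less catalyst. Two extreme readings of the plateau can then be solved in the head.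

In the first, the 4 mM of reagent stopped dusk, which makes reagent the limiting reagent. Plateau target over reagent charged gives 0.750, and I call this the target kept per reagent; it carries the scatter of the reading. Multiplied by each charge, it gives 30.0% for birch and 90.0% for larch. For oak it gives 300%, which is more than the starting material can yield, so this extreme puts oak at 100%.

In the second extreme, the catalyst stopped dusk after 200 targets per catalyst charged, its turnover number. Then 10 µM gives 20.0% in each of the three flasks, and the row hardly changes.

A real flask may hold some of both, so I place birch between 20.0% and 30.0%, and larch and oak between 20.0% and their first-extreme values. The row falls in neither extreme, and I commit to a rise.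

The forecast gives 29%, 82% and 97%, and says the row rises all the way, on these grounds: “I therefore read the plateau as reagent exhaustion”. Its larch figure is lower than my first-extreme value.

Birch, larch and oak give 24.3%, 76.9% and 83.6%, and the row rises all the way, as the forecast said.

    starting material + free catalyst → catalyst intermediate A (k = 25000 L mol⁻¹ s⁻¹)
    reagent + catalyst intermediate A → catalyst intermediate B (k = 3500 L mol⁻¹ s⁻¹)
    catalyst intermediate B → released group + catalyst intermediate C (k = 340 s⁻¹)
    catalyst intermediate C → free catalyst + target (k = 110 s⁻¹)
    reagent + free catalyst → spent catalyst (k = 0.0860 L mol⁻¹ s⁻¹)
    free catalyst + added ligand ⇌ idle complex (K = 2.60 × 10⁶ L mol⁻¹, k = 17000 L mol⁻¹ s⁻¹)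
    starting material + target → side product (k = 0.650 L mol⁻¹ s⁻¹)

Birch ends with reagent at 1.0% of its charge and side product at 30.5% of the starting material charged, each unit of side product counted as two. Target kept per reagent used in birch comes to 0.614, lower than the 0.750 read at dusk on the reagent charged. In larch, the same quotient at the end is 0.874.

The earlier runs and the new flask were generated by integration with made-up constants, and the scatter is random.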